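**Retrosynthetic overview**

1. The plan rests on the oxolane ring O–C7–C8–C8'–C9' (C7 carries ring A, C8 carries C9H2OH, C8' carries the benzylic C7'H2 of ring B, C9' is the ring OCH2). The cis pair C9/C7' across C8–C8' is read as a γ-lactone bridge C9(=O)–O–C7', and the segment C7–O–C9' as the carbonyl ylide of the ring A aldehyde.
2. Target 16 ⇒ acid 15 ⇒ cis-fused bicyclic lactone 13 by restoring the benzylic C7'–O bond; the C7' stereocentre only steers the cycloaddition and is removed by hydrogenolysis.
3. 13 ⇒ [3+2]: ylide 12 (C7–O–C9', from α-chloro ether 11) plus the C8=C8' bond of (S)-butenolide 8, forming C7–C8 and C8'–C9'.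
4. 8 ⇐ ring-closing metathesis of the acrylate of resolved (S)-aryl vinyl carbinol 5; 11 ⇐ bis(silylmethyl) acetal 10; both arms start from O-benzylsyringaldehyde 2.
5. Ring order: lactone ring (step 5), oxolane ring (step 8), then the lactone ring is opened again (step 9).

Key step: step 8

Remark on the chemistry: the lipase is assumed to acetylate the (R)-carbinol of 4, as it does with 1-arylalkan-1-ols of the same shape, so that the (S)-alcohol 5 is the one recovered. Compound 11 is used as the racemate because its stereocentre vanishes in ylide 12.

**Route**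

Step 1
Reactants: 1 syringaldehyde
Product: 2 4-(benzyloxy)-3,5-dimethoxybenzaldehyde
Conditions: BnBr, K2CO3, DMF, 60 °C
Reagents that add atoms: benzyl bromide, BrCc1ccccc1
Why: Williamson ether synthesis on the phenoxide, with the aldehyde inert to carbonate and the benzyl ether chosen because it leaves later in the same hydrogenolysis that opens the lactone.

Step 2
Reactants: 2 4-(benzyloxy)-3,5-dimethoxybenzaldehyde; 3 vinylmagnesium bromide
Product: 4 rac-1-[4-(benzyloxy)-3,5-dimethoxyphenyl]prop-2-en-1-ol
Conditions: THF, −78 → 0 °C; aq. NH4Cl
Reagents that add atoms: none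
Why: Grignard 1,2-addition to the aldehyde gives the racemic allylic benzylic alcohol, and the buffered quench avoids ionisation of this electron-rich carbinol.

Step 3
Reactants: 4 rac-1-[4-(benzyloxy)-3,5-dimethoxyphenyl]prop-2-en-1-ol
Product: 5 (S)-1-[4-(benzyloxy)-3,5-dimethoxyphenyl]prop-2-en-1-ol
Conditions: vinyl acetate, immobilised Candida antarctica lipase B (Novozym 435), MTBE, 30 °C, run to just beyond half conversion; chromatography
Reagents that add atoms: none
Why: Lipase-catalysed kinetic resolution by irreversible transesterification, in which the (R)-enantiomer (vinyl in the small pocket, aryl in the large one) should be acetylated and the wanted (S)-alcohol is recovered unchanged, so the stereocentre is selected and not made.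

Step 4
Reactants: 5 (S)-1-[4-(benzyloxy)-3,5-dimethoxyphenyl]prop-2-en-1-ol; 6 acryloyl chloride
Product: 7 (S)-1-[4-(benzyloxy)-3,5-dimethoxyphenyl]prop-2-en-1-yl acrylate
Conditions: Et3N, CH2Cl2, −20 → 0 °C
Reagents that add atoms: none
Why: O-acylation with an acid chloride under amine base leaves the C–O bond at the stereocentre intact, and the excess base removes HCl before it can ionise the benzylic allylic ester.

Step 5
Reactants: 7 (S)-1-[4-(benzyloxy)-3,5-dimethoxyphenyl]prop-2-en-1-yl acrylate
Product: 8 (S)-5-[4-(benzyloxy)-3,5-dimethoxyphenyl]furan-2(5H)-one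
Conditions: second-generation Grubbs catalyst (5 mol%), 1,4-benzoquinone (10 mol%), CH2Cl2 (0.01 M), 40 °C
Reagents that add atoms: none
Why: Ring-closing metathesis of the acrylate and vinyl groups closes the unsaturated five-membered lactone with loss of ethene, the stereocentre being a spectator and benzoquinone suppressing the ruthenium hydride double-bond migration that would racemise it.

Step 6
Reactants: 2 4-(benzyloxy)-3,5-dimethoxybenzaldehyde; 9 (trimethylsilyl)methanol
Product: 10 4-(benzyloxy)-3,5-dimethoxybenzaldehyde bis[(trimethylsilyl)methyl] acetal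
Conditions: 9 (2.5 equiv), TsOH·H2O (cat.), cyclohexane, reflux, Dean–Stark trap; Et3N quench
Reagents that add atoms: none
Why: Acid-catalysed acetalisation of the aldehyde with a primary alcohol, driven by azeotropic removal of water, with the benzyl ether and the C–Si bonds stable to catalytic sulfonic acid.

Step 7
Reactants: 10 4-(benzyloxy)-3,5-dimethoxybenzaldehyde bis[(trimethylsilyl)methyl] acetal
Product: 11 rac-[({[4-(benzyloxy)-3,5-dimethoxyphenyl]chloromethyl}oxy)methyl]trimethylsilane (α-chlorobenzyl (trimethylsilyl)methyl ether of ring A)
Conditions: AcCl (1.2 equiv), SOCl2 (cat.), CH2Cl2, 0 °C → rt; volatiles removed in vacuo, used crude at once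
Reagents that add atoms: acetyl chloride, CC(=O)Cl
Why: Acetal cleavage by an acyl chloride, in which one silylmethoxy group is acetylated and leaves as its ester while chloride captures the aryl-stabilised oxocarbenium ion, giving an α-chloro ether whose new centre is racemic and disappears in the next step.

Step 8
Reactants: 8 (S)-5-[4-(benzyloxy)-3,5-dimethoxyphenyl]furan-2(5H)-one; 11 rac-α-chlorobenzyl (trimethylsilyl)methyl ether of ring A
Product: 13 (3S,3aR,6S,6aS)-3,6-bis[4-(benzyloxy)-3,5-dimethoxyphenyl]tetrahydro-1H,3H-furo[3,4-c]furan-1-one (cis-fused 3,7-dioxabicyclo[3.3.0]octanone; lignan centres 7S,8S,8'R,7'S), via carbonyl ylide 12 (not isolated)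
Conditions: 11 (2 equiv), CsF (flame-dried, 2.5 equiv, added in portions), MeCN, 0 °C → rt, under argon
Reagents that add atoms: none
Why: Fluoride attacks silicon of 11 while chloride leaves (1,3-elimination by way of the O-silylmethyl oxocarbenium ion) and gives the non-stabilised carbonyl ylide 12, which adds to the electron-poor C8=C8' bond of 8 in a concerted suprafacial [3+2] cycloaddition; the closest known reaction is the fluoride-induced generation of such ylides from α-chloroalkyl silylmethyl ethers and their addition to enoates and enones. The oxolane ring closes by intermolecular [3+2] annulation onto the existing lactone ring, C7–C8 and C8'–C9' forming on the same alkene face, so the ring fusion is necessarily cis, which is the cis relation of C9 and C7' in the target. The orientation follows from the polarisation of 12, in which the donor aryl group holds the oxocarbenium character at C7 and leaves C9' as the carbanionic end, so C9' bonds to the β carbon C8' and C7 to the α carbon C8, a sense that also keeps the smaller CH2 terminus next to the substituted C7'. The configurations at C8 and C8' are controlled by ring B on C7', since the dipole approaches the butenolide face anti to it, as other dipoles and dienes do with 5-substituted butenolides. The configuration at C7 is controlled by the ylide geometry (ring A outward, inherited from the E oxocarbenium ion) together with an exo approach that turns the ylide oxygen away from the lactone ring, which puts ring A trans to C9 on the convex face; this exo preference is the selectivity least firmly secured by the substrate. The step also needs cycloaddition to outrun deprotonation at the acidic C7'–H of 8, which the excess of 11 and the portionwise addition of dry, sparingly soluble CsF should secure by keeping free fluoride low.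

Step 9
Reactants: 13 (3S,3aR,6S,6aS)-3,6-bis[4-(benzyloxy)-3,5-dimethoxyphenyl]tetrahydro-1H,3H-furo[3,4-c]furan-1-one
Product: 15 (2S,3S,4R)-4-(4-hydroxy-3,5-dimethoxybenzyl)-2-(4-hydroxy-3,5-dimethoxyphenyl)tetrahydrofuran-3-carboxylic acid, via bisphenol lactone 14 (not isolated)
Conditions: H2 (1 atm), 10% Pd/C, EtOAc–EtOH, rt; stopped when 14 is consumed
Reagents that add atoms: none
Why: Catalytic hydrogenolysis removes the two aryl benzyl ethers first and then the benzylic acyloxy bond C7'–O of the lactone, whose carboxylate is a far better leaving group on palladium than the alkoxide of the oxolane C7–O bond, so C7' becomes CH2 and the C9 acid is freed while C7, C8 and C8' are untouched.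

Step 10
Reactants: 15 (2S,3S,4R)-4-(4-hydroxy-3,5-dimethoxybenzyl)-2-(4-hydroxy-3,5-dimethoxyphenyl)tetrahydrofuran-3-carboxylic acid
Product: 16 (+)-(7S,8R,8'R)-5,5'-dimethoxylariciresinol
Conditions: BH3·SMe2 (5 equiv), THF, 0 °C → rt; MeOH quench
Reagents that add atoms: none
Why: Chemoselective borane reduction of the carboxylic acid through its acyloxyborane to the primary alcohol, in which the phenols only consume hydride as aryl borates that methanol cleaves, the benzylic ether is inert and the non-basic medium leaves C8 unable to epimerise.

**Compound list**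

1 | syringaldehyde (4-hydroxy-3,5-dimethoxybenzaldehyde) | COc1cc(C=O)cc(OC)c1O | starting material
2 | 4-(benzyloxy)-3,5-dimethoxybenzaldehyde | COc1cc(C=O)cc(OC)c1OCc1ccccc1 | intermediate
3 | vinylmagnesium bromide | C=C[Mg]Br | starting material
4 | rac-1-[4-(benzyloxy)-3,5-dimethoxyphenyl]prop-2-en-1-ol | C=CC(O)c1cc(OC)c(OCc2ccccc2)c(OC)c1 | intermediate
5 | (S)-1-[4-(benzyloxy)-3,5-dimethoxyphenyl]prop-2-en-1-ol | C=C[C@H](O)c1cc(OC)c(OCc2ccccc2)c(OC)c1 | intermediate
6 | acryloyl chloride | C=CC(=O)Cl | starting material
7 | (S)-1-[4-(benzyloxy)-3,5-dimethoxyphenyl]prop-2-en-1-yl acrylate | C=CC(=O)O[C@@H](C=C)c1cc(OC)c(OCc2ccccc2)c(OC)c1 | intermediate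
8 | (S)-5-[4-(benzyloxy)-3,5-dimethoxyphenyl]furan-2(5H)-one | O=C1C=C[C@@H](c2cc(OC)c(OCc3ccccc3)c(OC)c2)O1 | intermediate
9 | (trimethylsilyl)methanol | C[Si](C)(C)CO | starting material
10 | 4-(benzyloxy)-3,5-dimethoxybenzaldehyde bis[(trimethylsilyl)methyl] acetal | COc1cc(C(OC[Si](C)(C)C)OC[Si](C)(C)C)cc(OC)c1OCc1ccccc1 | intermediate
11 | rac-[({[4-(benzyloxy)-3,5-dimethoxyphenyl]chloromethyl}oxy)methyl]trimethylsilane | COc1cc(C(Cl)OC[Si](C)(C)C)cc(OC)c1OCc1ccccc1 | intermediate
12 | carbonyl ylide, 4-(benzyloxy)-3,5-dimethoxybenzylidene(methylide)oxonium (ring A–CH=O(+)–CH2(−)) | [CH2-][O+]=Cc1cc(OC)c(OCc2ccccc2)c(OC)c1 | intermediate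
13 | (3S,3aR,6S,6aS)-3,6-bis[4-(benzyloxy)-3,5-dimethoxyphenyl]tetrahydro-1H,3H-furo[3,4-c]furan-1-one (ring B at C3 and ring A at C6 both on the convex face) | [C@@H]1(c3cc(OC)c(OCc4ccccc4)c(OC)c3)[C@H]2CO[C@H](c3cc(OC)c(OCc4ccccc4)c(OC)c3)[C@H]2C(=O)O1 | intermediate
14 | (3S,3aR,6S,6aS)-3,6-bis(4-hydroxy-3,5-dimethoxyphenyl)tetrahydro-1H,3H-furo[3,4-c]furan-1-one (bisphenol lactone) | [C@@H]1(c3cc(OC)c(O)c(OC)c3)[C@H]2CO[C@H](c3cc(OC)c(O)c(OC)c3)[C@H]2C(=O)O1 | intermediate
15 | (2S,3S,4R)-4-(4-hydroxy-3,5-dimethoxybenzyl)-2-(4-hydroxy-3,5-dimethoxyphenyl)tetrahydrofuran-3-carboxylic acid | COc1cc(C[C@H]2CO[C@H](c3cc(OC)c(O)c(OC)c3)[C@H]2C(=O)O)cc(OC)c1O | intermediate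
16 | (+)-(7S,8R,8'R)-5,5'-dimethoxylariciresinol, 4-{[(3R,4R,5S)-5-(4-hydroxy-3,5-dimethoxyphenyl)-4-(hydroxymethyl)tetrahydrofuran-3-yl]methyl}-2,6-dimethoxyphenol | COc1cc(C[C@H]2CO[C@H](c3cc(OC)c(O)c(OC)c3)[C@H]2CO)cc(OC)c1O | target

**Step count and risks**

Total step count: 10. Longest linear sequence: 8 steps (1, 2, 3, 4, 5, 8, 9, 10); steps 6 and 7 form the side arm that joins at step 8.

Steps most likely to fail:

Step 8. The dipole may approach with its oxygen over the lactone ring (endo mode), which would place ring A cis to C9, so exo selectivity at C7 may be poor. Fluoride may also deprotonate C7'–H of 8 and erode its enantiomeric purity before the ylide traps it; the enantiomeric purity of 13 would be checked against a racemic sample. The fallback replaces kinetic control at C7 by thermodynamic control. It sets out from 8 and 11: the cycloaddition is run as before and the C7 epimer of 13 with ring A on the concave face, F1, is separated. F1 is then treated with catalytic camphorsulfonic acid in CH2Cl2 at room temperature. Reversible heterolysis of the benzylic C7–O bond, followed by re-closure of the para-alkoxybenzyl cation on the C9' hydroxyl, interconverts F1 and 13. Capture of the cation by ring B is excluded because C7 and ring B lie trans across the lactone ring. The isomer with ring A on the convex face should be favoured, probably only moderately, so recovered F1 would be resubmitted. The route is rejoined at 13.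

Step 9. Hydrogenolysis may run on to the second benzylic C–O bond (C7–O of the oxolane) and give the ring-opened acid, or it may stall at the lactone stage. The fallback separates the two events and cleaves C7'–O by an ionic path. It sets out from 13: a short hydrogenolysis (H2, Pd/C, EtOAc, interrupted after debenzylation) gives 14, now isolated. Treatment of 14 with NaBH4 in aqueous NaOH–EtOH at 0 °C → room temperature should let the ring B phenoxide expel the C9 carboxylate in a 1,6-elimination, giving the para-quinone methide acid F2. Hydride then adds at C7' and acidification gives 15. The C7–O bond would have to release an alkoxide and should stay closed. The route is rejoined at 15.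

Step 5. Metathesis of the electron-poor acrylate may be slow, which gives time for ruthenium hydride species to move the ring double bond toward ring B (loss of the C7' configuration) or for the allylic benzylic ester to ionise and rearrange. The fallback builds the butenolide by alkyne semireduction and replaces steps 2 to 5. It sets out from 2 and methyl propiolate: Me2Zn with a ProPhenol ligand (enantiomer chosen for the required sense) should give the propargylic alcohol methyl (R)-4-[4-(benzyloxy)-3,5-dimethoxyphenyl]-4-hydroxybut-2-ynoate F3, which has the same spatial arrangement as 8. Semihydrogenation (H2, Pd/CaCO3 poisoned with Pb(OAc)2, quinoline, EtOAc) gives the (Z)-hydroxy enoate F4, which lactonises on standing or with catalytic acid. The route is rejoined at 8.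

**Further compounds**

F1 | step 8 | (3S,3aR,6R,6aS)-3,6-bis[4-(benzyloxy)-3,5-dimethoxyphenyl]tetrahydro-1H,3H-furo[3,4-c]furan-1-one (C7 epimer of 13) | [C@@H]1(c3cc(OC)c(OCc4ccccc4)c(OC)c3)[C@H]2CO[C@@H](c3cc(OC)c(OCc4ccccc4)c(OC)c3)[C@H]2C(=O)O1
F2 | step 9 | (2S,3S,4R)-4-[(3,5-dimethoxy-4-oxocyclohexa-2,5-dien-1-ylidene)methyl]-2-(4-hydroxy-3,5-dimethoxyphenyl)tetrahydrofuran-3-carboxylic acid (para-quinone methide acid) | COC1=CC(=C[C@H]2CO[C@H](c3cc(OC)c(O)c(OC)c3)[C@H]2C(=O)O)C=C(OC)C1=O
F3 | step 5 | methyl (R)-4-[4-(benzyloxy)-3,5-dimethoxyphenyl]-4-hydroxybut-2-ynoate | COC(=O)C#C[C@@H](c1cc(OC)c(OCc2ccccc2)c(OC)c1)O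
F4 | step 5 | methyl (S,Z)-4-[4-(benzyloxy)-3,5-dimethoxyphenyl]-4-hydroxybut-2-enoate | COC(=O)/C=C\[C@@H](c1cc(OC)c(OCc2ccccc2)c(OC)c1)O
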